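**Assumption:** the target SMILES defines only C3 (S) and leaves the biaryl axis open, so the route controls C3 and delivers the compound as the mixture of its two atropo-diastereomers.

## Retrosynthetic overview

1. The target comes from lactam 24 by C1=O reduction. The nitrogen ring is closed last, by lactamisation of amino ester 23.
2. The key C3–C4 bond is made by a Mannich-type addition of the laterally lithiated biaryl toluate 21 (a vinylogous ester enolate) to the N-sulfinyl acetaldimine 20, which sets C3.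
3. Biaryl toluate 17 comes from Suzuki coupling of bromo-orsellinate 16 (from 3,5-dimethoxytoluene) with naphthyl boronate 10.
4. The naphthalene is built first: Stobbe condensation of 2-bromo-5-methoxybenzaldehyde with diethyl succinate, then Friedel–Crafts ring closure. The bromine blocks one ortho position and later serves as the coupling handle.
5. Ring order: second naphthalene ring, then the biaryl bond, then the tetrahydropyridine ring.

## Route

**Step 1**
Reactants: 1 2-bromo-5-methoxybenzaldehyde; 2 diethyl succinate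
Product: 3 (E)-4-(2-bromo-5-methoxyphenyl)-3-(ethoxycarbonyl)but-3-enoic acid
Conditions: KOt-Bu, t-BuOH, reflux; then aq. HCl
Reagents that add atoms: none
Why: Stobbe condensation: aldol addition of the succinate enolate to the non-enolisable aldehyde, lactonisation and E1cB opening of the paraconate give the (E)-half-ester irreversibly as its carboxylate.

**Step 2**
Reactants: 3 (E)-4-(2-bromo-5-methoxyphenyl)-3-(ethoxycarbonyl)but-3-enoic acid
Product: 4 ethyl 4-acetoxy-8-bromo-5-methoxynaphthalene-2-carboxylate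
Conditions: Ac2O, NaOAc, 140 °C
Reagents that add atoms: acetic anhydride CC(=O)OC(C)=O
Why: The mixed anhydride undergoes intramolecular Friedel–Crafts acylation at the only free ortho carbon (activated by the ortho OMe, the other ortho position carrying Br), and the naphthol formed is acetylated in situ.

**Step 3**
Reactants: 4 ethyl 4-acetoxy-8-bromo-5-methoxynaphthalene-2-carboxylate
Product: 5 ethyl 8-bromo-4-hydroxy-5-methoxynaphthalene-2-carboxylate
Conditions: HCl (cat.), EtOH, 60 °C
Reagents that add atoms: none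
Why: Acid-catalysed transesterification removes the aryl acetate, and the ethyl ester is unchanged in ethanol.

**Step 4**
Reactants: 5 ethyl 8-bromo-4-hydroxy-5-methoxynaphthalene-2-carboxylate
Product: 6 ethyl 8-bromo-4,5-dimethoxynaphthalene-2-carboxylate
Conditions: MeI, K2CO3, DMF, 40 °C
Reagents that add atoms: iodomethane CI
Why: Williamson O-methylation of the naphthoxide, with DMF and gentle warming to overcome the peri hydrogen bond.

**Step 5**
Reactants: 6 ethyl 8-bromo-4,5-dimethoxynaphthalene-2-carboxylate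
Product: 7 (8-bromo-4,5-dimethoxynaphthalen-2-yl)methanol
Conditions: i-Bu2AlH, CH2Cl2, −78 → 0 °C; aq. potassium sodium tartrate
Reagents that add atoms: none
Why: Hydride reduction of the ester to the primary alcohol, which leaves the aryl bromide and aryl ethers untouched.

**Step 6**
Reactants: 7 (8-bromo-4,5-dimethoxynaphthalen-2-yl)methanol
Product: 8 1-bromo-7-(bromomethyl)-4,5-dimethoxynaphthalene
Conditions: PBr3, CH2Cl2, 0 °C
Reagents that add atoms: phosphorus tribromide BrP(Br)Br
Why: The benzylic alcohol is activated as its phosphite ester and displaced by bromide (SN2).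

**Step 7**
Reactants: 8 1-bromo-7-(bromomethyl)-4,5-dimethoxynaphthalene
Product: 9 1-bromo-4,5-dimethoxy-7-methylnaphthalene
Conditions: LiBHEt3, THF, 0 °C
Reagents that add atoms: none
Why: SN2 hydride displacement of the benzylic bromide is fast at 0 °C, while the aryl bromide is inert under these conditions.

**Step 8**
Reactants: 9 1-bromo-4,5-dimethoxy-7-methylnaphthalene
Product: 10 2-(4,5-dimethoxy-7-methylnaphthalen-1-yl)-4,4,5,5-tetramethyl-1,3,2-dioxaborolane
Conditions: B2pin2, PdCl2(dppf) (3 mol %), KOAc, 1,4-dioxane, 90 °C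
Reagents that add atoms: bis(pinacolato)diboron CC1(C)OB(OC1(C)C)B1OC(C)(C)C(C)(C)O1
Why: Miyaura borylation of the aryl bromide; the weak base KOAc prevents homocoupling.

**Step 9**
Reactants: 11 3,5-dimethoxytoluene
Product: 13 2,4-dimethoxy-6-methylbenzaldehyde, via aryl iminium chloride 12 (not isolated)
Conditions: POCl3, DMF, 0 → 80 °C; then H2O
Reagents that add atoms: N,N-dimethylformamide CN(C)C=O; water O
Why: Vilsmeier–Haack formylation occurs para to one OMe and ortho to the other (next to the methyl) in preference to the crowded position between the two OMe groups, and water hydrolyses the iminium salt.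

**Step 10**
Reactants: 13 2,4-dimethoxy-6-methylbenzaldehyde
Product: 14 2,4-dimethoxy-6-methylbenzoic acid
Conditions: NaClO2, NaH2PO4, 2-methyl-2-butene, t-BuOH/H2O, rt
Reagents that add atoms: sodium chlorite [Na+].[O-]Cl=O
Why: Pinnick oxidation; the alkene scavenges HOCl so the electron-rich ring is not chlorinated.

**Step 11**
Reactants: 14 2,4-dimethoxy-6-methylbenzoic acid
Product: 15 methyl 2,4-dimethoxy-6-methylbenzoate
Conditions: MeI, K2CO3, DMF, rt
Reagents that add atoms: iodomethane CI
Why: SN2 O-alkylation of the carboxylate avoids attack at the di-ortho-substituted carbonyl, which would make Fischer esterification slow.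

**Step 12**
Reactants: 15 methyl 2,4-dimethoxy-6-methylbenzoate
Product: 16 methyl 3-bromo-4,6-dimethoxy-2-methylbenzoate
Conditions: NBS, MeCN, 0 °C → rt, dark
Reagents that add atoms: N-bromosuccinimide O=C1CCC(=O)N1Br
Why: Electrophilic aromatic bromination goes para to the 6-OMe and ortho to the 4-OMe (beside the methyl), as in the NBS bromination of 3,5-dimethoxytoluene, and not between the two OMe groups.

**Step 13**
Reactants: 16 methyl 3-bromo-4,6-dimethoxy-2-methylbenzoate; 10 2-(4,5-dimethoxy-7-methylnaphthalen-1-yl)-4,4,5,5-tetramethyl-1,3,2-dioxaborolane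
Product: 17 methyl 3-(4,5-dimethoxy-7-methylnaphthalen-1-yl)-4,6-dimethoxy-2-methylbenzoate
Conditions: Pd(OAc)2 (5 mol %), SPhos (10 mol %), K3PO4, toluene/H2O 10:1, 100 °C
Reagents that add atoms: none
Why: Suzuki–Miyaura coupling with a bulky biaryl dialkylphosphine ligand, which handles electron-rich, tri-ortho-substituted partners; the hindered methyl ester survives the phosphate base and 17 is racemic about the new axis.

**Step 14**
Reactants: 18 2-methylpropane-2-sulfinamide; 19 acetaldehyde
Product: 20 (E)-N-ethylidene-2-methylpropane-2-sulfinamide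
Conditions: MgSO4, PPTS (cat.), CH2Cl2, rt
Reagents that add atoms: none
Why: Acid-catalysed condensation with a desiccant gives the (E)-N-sulfinyl aldimine, and the sulfur stereocentre is not touched.

**Step 15**
Reactants: 17 methyl 3-(4,5-dimethoxy-7-methylnaphthalen-1-yl)-4,6-dimethoxy-2-methylbenzoate; 20 (E)-N-ethylidene-2-methylpropane-2-sulfinamide
Product: 22 methyl 2-{(2S)-2-[(tert-butylsulfinyl)amino]propyl}-3-(4,5-dimethoxy-7-methylnaphthalen-1-yl)-4,6-dimethoxybenzoate, via lithiated toluate 21 (not isolated)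
Conditions: LiN(i-Pr)2 (1.1 equiv), THF, −78 °C; then 20 (1.5 equiv, enantiomer giving the required C3 configuration), −78 °C; AcOH quench at −78 °C
Reagents that add atoms: none
Why: Lateral lithiation gives a vinylogous ester enolate that adds to the sulfinimine in a Mannich-type reaction through a lithium-chelated six-membered chair with tert-butyl equatorial, so the sulfinyl group of the chosen enantiomer directs attack to the Re face of C=N and sets C3 as S.

**Step 16**
Reactants: 22 methyl 2-{(2S)-2-[(tert-butylsulfinyl)amino]propyl}-3-(4,5-dimethoxy-7-methylnaphthalen-1-yl)-4,6-dimethoxybenzoate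
Product: 24 (3S)-5-(4,5-dimethoxy-7-methylnaphthalen-1-yl)-6,8-dimethoxy-3-methyl-3,4-dihydroisoquinolin-1(2H)-one, via amino ester 23 (not isolated)
Conditions: HCl (4 M in dioxane), MeOH, 0 °C → rt; evaporate; K2CO3, MeOH, 65 °C
Reagents that add atoms: none
Why: Acidic methanolysis cleaves the S–N bond without touching C3, and the freed primary amine closes the six-membered lactam by intramolecular aminolysis of the methyl ester.

**Step 17**
Reactants: 24 (3S)-5-(4,5-dimethoxy-7-methylnaphthalen-1-yl)-6,8-dimethoxy-3-methyl-3,4-dihydroisoquinolin-1(2H)-one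
Product: 25 (3S)-5-(4,5-dimethoxy-7-methylnaphthalen-1-yl)-6,8-dimethoxy-3-methyl-1,2,3,4-tetrahydroisoquinoline
Conditions: LiAlH4, THF, reflux; H2O/aq. NaOH work-up
Reagents that add atoms: none
Why: Hydride reduction of the secondary lactam turns C1=O into CH2; C3 is not alpha to the carbonyl and keeps its configuration.

## Compound list

1 | 2-bromo-5-methoxybenzaldehyde | COc1ccc(Br)c(C=O)c1 | starting material
2 | diethyl succinate | CCOC(=O)CCC(=O)OCC | starting material
3 | (E)-4-(2-bromo-5-methoxyphenyl)-3-(ethoxycarbonyl)but-3-enoic acid | CCOC(=O)/C(CC(=O)O)=C/c1cc(OC)ccc1Br | intermediate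
4 | ethyl 4-acetoxy-8-bromo-5-methoxynaphthalene-2-carboxylate | CCOC(=O)c1cc(OC(C)=O)c2c(OC)ccc(Br)c2c1 | intermediate
5 | ethyl 8-bromo-4-hydroxy-5-methoxynaphthalene-2-carboxylate | CCOC(=O)c1cc(O)c2c(OC)ccc(Br)c2c1 | intermediate
6 | ethyl 8-bromo-4,5-dimethoxynaphthalene-2-carboxylate | CCOC(=O)c1cc(OC)c2c(OC)ccc(Br)c2c1 | intermediate
7 | (8-bromo-4,5-dimethoxynaphthalen-2-yl)methanol | OCc1cc(OC)c2c(OC)ccc(Br)c2c1 | intermediate
8 | 1-bromo-7-(bromomethyl)-4,5-dimethoxynaphthalene | BrCc1cc(OC)c2c(OC)ccc(Br)c2c1 | intermediate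
9 | 1-bromo-4,5-dimethoxy-7-methylnaphthalene | Cc1cc(OC)c2c(OC)ccc(Br)c2c1 | intermediate
10 | 2-(4,5-dimethoxy-7-methylnaphthalen-1-yl)-4,4,5,5-tetramethyl-1,3,2-dioxaborolane | Cc1cc(OC)c2c(OC)ccc(B3OC(C)(C)C(C)(C)O3)c2c1 | intermediate
11 | 3,5-dimethoxytoluene | Cc1cc(OC)cc(OC)c1 | starting material
12 | N-[(2,4-dimethoxy-6-methylphenyl)methylidene]-N-methylmethanaminium chloride (formed in the flask) | C[N+](C)=Cc1c(C)cc(OC)cc1OC.[Cl-] | intermediate
13 | 2,4-dimethoxy-6-methylbenzaldehyde | Cc1cc(OC)cc(OC)c1C=O | intermediate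
14 | 2,4-dimethoxy-6-methylbenzoic acid | Cc1cc(OC)cc(OC)c1C(=O)O | intermediate
15 | methyl 2,4-dimethoxy-6-methylbenzoate | COC(=O)c1c(C)cc(OC)cc1OC | intermediate
16 | methyl 3-bromo-4,6-dimethoxy-2-methylbenzoate | COC(=O)c1c(C)c(Br)c(OC)cc1OC | intermediate
17 | methyl 3-(4,5-dimethoxy-7-methylnaphthalen-1-yl)-4,6-dimethoxy-2-methylbenzoate (racemic about the axis) | COC(=O)c1c(C)c(-c2ccc(OC)c3c(OC)cc(C)cc23)c(OC)cc1OC | intermediate
18 | 2-methylpropane-2-sulfinamide (one enantiomer; sulfur configuration not encoded in its SMILES or those of its derivatives) | CC(C)(C)S(=O)N | starting material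
19 | acetaldehyde | CC=O | starting material
20 | (E)-N-ethylidene-2-methylpropane-2-sulfinamide | CC(C)(C)S(=O)/N=C/C | intermediate
21 | methyl 3-(4,5-dimethoxy-7-methylnaphthalen-1-yl)-2-(lithiomethyl)-4,6-dimethoxybenzoate (formed in the flask) | COC(=O)c1c(C[Li])c(-c2ccc(OC)c3c(OC)cc(C)cc23)c(OC)cc1OC | intermediate
22 | methyl 2-{(2S)-2-[(tert-butylsulfinyl)amino]propyl}-3-(4,5-dimethoxy-7-methylnaphthalen-1-yl)-4,6-dimethoxybenzoate | COC(=O)c1c(C[C@H](C)NS(=O)C(C)(C)C)c(-c2ccc(OC)c3c(OC)cc(C)cc23)c(OC)cc1OC | intermediate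
23 | methyl 2-[(2S)-2-aminopropyl]-3-(4,5-dimethoxy-7-methylnaphthalen-1-yl)-4,6-dimethoxybenzoate (formed in the flask) | COC(=O)c1c(C[C@H](C)N)c(-c2ccc(OC)c3c(OC)cc(C)cc23)c(OC)cc1OC | intermediate
24 | (3S)-5-(4,5-dimethoxy-7-methylnaphthalen-1-yl)-6,8-dimethoxy-3-methyl-3,4-dihydroisoquinolin-1(2H)-one | COc1cc(OC)c(-c2ccc(OC)c3c(OC)cc(C)cc23)c2c1C(=O)N[C@@H](C)C2 | intermediate
25 | (3S)-5-(4,5-dimethoxy-7-methylnaphthalen-1-yl)-6,8-dimethoxy-3-methyl-1,2,3,4-tetrahydroisoquinoline | COc1cc(OC)c(-c2ccc(OC)c3c(OC)cc(C)cc23)c2c1CN[C@@H](C)C2 | target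

## Step count and risks

Total steps: 17. Longest linear sequence: 12 (steps 1–8, 13, 15, 16, 17).

**Step 13 (tri-ortho-substituted Suzuki coupling).** The electron-rich naphthyl boronate may protodeboronate faster than it couples with the hindered bromide. The fallback sets out from 9 and comes back at 17. Bromine–lithium exchange on 9 (n-BuLi, THF, −78 °C) gives (4,5-dimethoxy-7-methylnaphthalen-1-yl)lithium F1. ZnCl2 converts it into (4,5-dimethoxy-7-methylnaphthalen-1-yl)zinc chloride F2. Negishi coupling of F2 with 16 (Pd(OAc)2/SPhos, THF, 60 °C) then gives 17. The organozinc transmetalates readily with hindered partners, tolerates the ester and cannot protodeboronate.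

**Step 15 (Mannich-type addition of the hindered benzylic anion).** The carbanion sits next to the perpendicular naphthyl group and the aldimine is enolisable, so proton transfer or a low diastereomer ratio is possible. If the open transition state prevailed over the chelated one, the induction at C3 from a given enantiomer of 20 would be reversed. The fallback sets out from 15 and comes back at 24; it makes the C3–C4 bond before the biaryl bond.
- LiN(i-Pr)2 on 15 gives methyl 2-(lithiomethyl)-4,6-dimethoxybenzoate F3, the classical unhindered orsellinate anion.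
- Addition of F3 to the enantiomer of 20 that delivers the drawn C3 configuration gives methyl 2-{(2S)-2-[(tert-butylsulfinyl)amino]propyl}-4,6-dimethoxybenzoate F4.
- HCl/MeOH frees methyl 2-[(2S)-2-aminopropyl]-4,6-dimethoxybenzoate F5, which closes with K2CO3/MeOH to (3S)-6,8-dimethoxy-3-methyl-3,4-dihydroisoquinolin-1(2H)-one F6.
- NBS in MeCN brominates para to the 8-OMe to give (3S)-5-bromo-6,8-dimethoxy-3-methyl-3,4-dihydroisoquinolin-1(2H)-one F7.
- Suzuki coupling of F7 with 10 (Pd(OAc)2, SPhos, K3PO4) gives 24.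

**Step 16 (lactamisation onto a di-ortho-substituted ester).** The ester is flanked by OMe and the side chain, and aminolysis may stall. The fallback sets out from 22 and comes back at 25; it closes the ring by N-alkylation instead of acylation.
- LiAlH4 (THF, 0 °C → rt) reduces the ester of 22 to N-[(2S)-1-[2-(4,5-dimethoxy-7-methylnaphthalen-1-yl)-6-(hydroxymethyl)-3,5-dimethoxyphenyl]propan-2-yl]-2-methylpropane-2-sulfinamide F8.
- MsCl/Et3N/LiCl gives N-[(2S)-1-[6-(chloromethyl)-2-(4,5-dimethoxy-7-methylnaphthalen-1-yl)-3,5-dimethoxyphenyl]propan-2-yl]-2-methylpropane-2-sulfinamide F9.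
- KOt-Bu in THF closes the ring by intramolecular N-alkylation of the sulfinamide anion to (3S)-2-(tert-butylsulfinyl)-5-(4,5-dimethoxy-7-methylnaphthalen-1-yl)-6,8-dimethoxy-3-methyl-1,2,3,4-tetrahydroisoquinoline F10.
- HCl/MeOH, then aqueous NaOH, gives 25.

## Further compounds

F1 | step 13 | (4,5-dimethoxy-7-methylnaphthalen-1-yl)lithium | [Li]c1ccc(OC)c2c(OC)cc(C)cc12
F2 | step 13 | (4,5-dimethoxy-7-methylnaphthalen-1-yl)zinc chloride | Cl[Zn]c1ccc(OC)c2c(OC)cc(C)cc12
F3 | step 15 | methyl 2-(lithiomethyl)-4,6-dimethoxybenzoate | COC(=O)c1c(C[Li])cc(OC)cc1OC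
F4 | step 15 | methyl 2-{(2S)-2-[(tert-butylsulfinyl)amino]propyl}-4,6-dimethoxybenzoate | COC(=O)c1c(C[C@H](C)NS(=O)C(C)(C)C)cc(OC)cc1OC
F5 | step 15 | methyl 2-[(2S)-2-aminopropyl]-4,6-dimethoxybenzoate | COC(=O)c1c(C[C@H](C)N)cc(OC)cc1OC
F6 | step 15 | (3S)-6,8-dimethoxy-3-methyl-3,4-dihydroisoquinolin-1(2H)-one | COc1cc(OC)c2c(c1)C[C@H](C)NC2=O
F7 | step 15 | (3S)-5-bromo-6,8-dimethoxy-3-methyl-3,4-dihydroisoquinolin-1(2H)-one | COc1cc(OC)c2c(c1Br)C[C@H](C)NC2=O
F8 | step 16 | N-[(2S)-1-[2-(4,5-dimethoxy-7-methylnaphthalen-1-yl)-6-(hydroxymethyl)-3,5-dimethoxyphenyl]propan-2-yl]-2-methylpropane-2-sulfinamide | OCc1c(C[C@H](C)NS(=O)C(C)(C)C)c(-c2ccc(OC)c3c(OC)cc(C)cc23)c(OC)cc1OC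
F9 | step 16 | N-[(2S)-1-[6-(chloromethyl)-2-(4,5-dimethoxy-7-methylnaphthalen-1-yl)-3,5-dimethoxyphenyl]propan-2-yl]-2-methylpropane-2-sulfinamide | ClCc1c(C[C@H](C)NS(=O)C(C)(C)C)c(-c2ccc(OC)c3c(OC)cc(C)cc23)c(OC)cc1OC
F10 | step 16 | (3S)-2-(tert-butylsulfinyl)-5-(4,5-dimethoxy-7-methylnaphthalen-1-yl)-6,8-dimethoxy-3-methyl-1,2,3,4-tetrahydroisoquinoline | COc1cc(OC)c(-c2ccc(OC)c3c(OC)cc(C)cc23)c2c1CN(S(=O)C(C)(C)C)[C@@H](C)C2
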